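The carbocycle is cut at C1′–C2′, the bond between the methyl-bearing quaternary carbon and the carbon that carries the exocyclic methylene. This C(=CH2)–C(CH3) pair is the retron of a reductive 1,7-enyne cyclisation. In one Pd–H operation a terminal alkyne becomes C2′=CH2 and a 1,1-disubstituted alkene becomes C1′ plus its methyl. The same operation closes the six-membered ring and sets C1′ under control of the propargylic methyl centre C3′. The precursor is an open enyne chain hanging from a finished, enantiopure 2H-chromene. It is assembled from (S)-linalool, a bromoiodoguaiacol ether and an Evans-derived (R)-enyne. Deprotection and phenol-to-quinone oxidation finish the synthesis.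

Key step: step 15

Locants: the chromene atoms are O1 and C2–C8a. The carbocycle atoms are C1′ (quaternary), C2′ (=CH2), C3′ (CH–CH3) and C4′–C6′ (CH2).
Assumption: (S)-(+)-linalool (coriandrol) is taken as a commercial chiral-pool material of high enantiomeric purity.

Step 1
Reactants: 1 5-bromo-2-methoxyphenol
Product: 2 4-bromo-1-methoxy-2-(methoxymethoxy)benzene
Conditions: MOMCl, i-Pr2NEt, CH2Cl2, 0 °C to rt
Reagents that add atoms: chloromethyl methyl ether (MOMCl), COCCl
Why: Base-mediated O-alkylation (MOM protection) masks the phenol that later becomes the C5 carbonyl and installs the directing group for step 2; no stereocentre is involved.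

Step 2
Reactants: 2 4-bromo-1-methoxy-2-(methoxymethoxy)benzene
Product: 4 1-bromo-2-iodo-4-methoxy-3-(methoxymethoxy)benzene, via aryllithium 3 (not isolated)
Conditions: LDA (commercial solution), THF, −78 °C; then I2, THF, −78 °C
Reagents that add atoms: iodine, II
Why: Directed ortho-metalation removes the C–H flanked by OMOM (coordination) and Br (induction), by far the most acidic one, the aryllithium is kept at −78 °C to suppress benzyne formation and halogen dance, and iodinolysis gives an I/Br pair of graded reactivity.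

Step 3
Reactants: 4 1-bromo-2-iodo-4-methoxy-3-(methoxymethoxy)benzene; 5 (S)-(+)-linalool
Product: 7 (3S)-1-[6-bromo-3-methoxy-2-(methoxymethoxy)phenyl]-3,7-dimethyloct-6-en-3-ol, via alkylborane 6 (not isolated)
Conditions: 5, 9-BBN (2 equiv), THF, 0 °C to rt; then 4, Pd(dppf)Cl2·CH2Cl2 (5 mol %), 3 M aq NaOH, THF, 60 °C
Reagents that add atoms: none
Why: Chemoselective hydroboration of the monosubstituted vinyl group (the trisubstituted alkene is inert and any O-borinate is hydrolysed by the aqueous base), followed by B-alkyl Suzuki–Miyaura coupling at the more reactive C–I bond, joins C4 to C4a; the carbinol stereocentre of linalool (future C2) is not touched.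

Step 4
Reactants: 7 (3S)-1-[6-bromo-3-methoxy-2-(methoxymethoxy)phenyl]-3,7-dimethyloct-6-en-3-ol
Product: 8 (2S)-6-methoxy-5-(methoxymethoxy)-2-methyl-2-(4-methylpent-3-en-1-yl)chromane
Conditions: Pd(OAc)2 (5 mol %), 2-(di-tert-butylphosphino)-1,1′-binaphthyl, Cs2CO3, toluene, 80 °C
Reagents that add atoms: none
Why: Intramolecular Buchwald–Hartwig C–O coupling of a tertiary alcohol (no β-hydride on the alkoxide carbon) closes the pyran ring by making the aryl–O bond, so the C–O bond at the stereocentre is never broken and C2 is retained.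

Step 5
Reactants: 8 (2S)-6-methoxy-5-(methoxymethoxy)-2-methyl-2-(4-methylpent-3-en-1-yl)chromane
Product: 9 3-[(2R)-6-methoxy-5-(methoxymethoxy)-2-methylchroman-2-yl]propanal
Conditions: OsO4 (2 mol %), NaIO4, 2,6-lutidine, 1,4-dioxane–H2O, rt
Reagents that add atoms: osmium tetroxide (catalytic oxygen carrier), O=[Os](=O)(=O)=O; sodium periodate (terminal oxidant), [Na+].[O-]I(=O)(=O)=O
Why: Lemieux–Johnson cleavage of the only alkene removes the isopropylidene unit as acetone and avoids ozone on the electron-rich arene; the C2 descriptor changes by CIP ranking only.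

Step 6
Reactants: 9 3-[(2R)-6-methoxy-5-(methoxymethoxy)-2-methylchroman-2-yl]propanal
Product: 10 (2S)-2-(but-3-yn-1-yl)-6-methoxy-5-(methoxymethoxy)-2-methylchromane
Conditions: dimethyl (1-diazo-2-oxopropyl)phosphonate, K2CO3, MeOH, 0 °C to rt
Reagents that add atoms: Ohira–Bestmann reagent, CC(=O)C(=[N+]=[N-])P(=O)(OC)OC
Why: Ohira–Bestmann (Seyferth–Gilbert) homologation of a non-epimerisable aldehyde gives the terminal alkyne whose two carbons become C1′ and its methyl group.

Step 7
Reactants: 10 (2S)-2-(but-3-yn-1-yl)-6-methoxy-5-(methoxymethoxy)-2-methylchromane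
Product: 11 (2S)-2-(but-3-yn-1-yl)-6-methoxy-5-(methoxymethoxy)-2-methyl-2H-chromene
Conditions: DDQ (1.3 equiv), dry 1,4-dioxane, 90 °C
Reagents that add atoms: none
Why: DDQ dehydrogenation abstracts hydride from benzylic C4, whose cation is stabilised by the ortho oxygens at C5 and C8a, loss of H-3 then gives the 2H-chromene, and the quaternary C2 blocks further oxidation.

Step 8
Reactants: 11 (2S)-2-(but-3-yn-1-yl)-6-methoxy-5-(methoxymethoxy)-2-methyl-2H-chromene
Product: 13 (2S)-2-(3-iodobut-3-en-1-yl)-6-methoxy-5-(methoxymethoxy)-2-methyl-2H-chromene, via alkenylalane 12 (not isolated)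
Conditions: Ni(dppp)Cl2 (3 mol %), DIBAL-H (1.3 equiv), THF, 0 °C to rt; then I2, THF, −78 to 0 °C
Reagents that add atoms: iodine, II
Why: Nickel-catalysed α-selective (Markovnikov) hydroalumination of the terminal alkyne and iodinolysis of the C–Al bond give the 2-iodo-1-alkene, and I2 rather than an N-halo imide spares the electron-rich arene.

Step 9
Reactants: 14 (S)-4-benzyl-3-propionyloxazolidin-2-one
Product: 16 (S)-4-benzyl-3-[(R)-2-methylpent-4-enoyl]oxazolidin-2-one, via sodium enolate 15 (not isolated)
Conditions: NaHMDS, THF, −78 °C; then allyl iodide, −78 °C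
Reagents that add atoms: allyl iodide, C=CCI
Why: Evans asymmetric alkylation: the chelated (Z)-sodium enolate is allylated on the face opposite the benzyl group, which sets the (R)-methyl stereocentre (future C3′).

Step 10
Reactants: 16 (S)-4-benzyl-3-[(R)-2-methylpent-4-enoyl]oxazolidin-2-one
Product: 17 (R)-2-methylpent-4-en-1-ol
Conditions: LiBH4, MeOH (1 equiv), Et2O, 0 °C
Reagents that add atoms: none
Why: Reductive cleavage of the imide with LiBH4 gives the primary alcohol without touching the α-stereocentre or the alkene and returns the auxiliary.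

Step 11
Reactants: 17 (R)-2-methylpent-4-en-1-ol
Product: 18 (R)-2-methylpent-4-enal
Conditions: TEMPO (10 mol %), PhI(OAc)2, CH2Cl2, rt; used as a washed and dried CH2Cl2 solution
Reagents that add atoms: none
Why: The TEMPO/PhI(OAc)2 oxidation stops at the aldehyde under nearly neutral conditions, so the α-stereocentre should not epimerise, and the volatile product is not concentrated.

Step 12
Reactants: 18 (R)-2-methylpent-4-enal
Product: 19 (R)-1,1-dibromo-3-methylhexa-1,5-diene
Conditions: CBr4, PPh3, CH2Cl2, 0 °C
Reagents that add atoms: carbon tetrabromide, BrC(Br)(Br)Br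
Why: The first stage of the Corey–Fuchs sequence (Wittig-type dibromoolefination) is non-basic and keeps the allylic stereocentre intact.

Step 13
Reactants: 19 (R)-1,1-dibromo-3-methylhexa-1,5-diene
Product: 21 (R)-trimethyl(3-methylhex-5-en-1-yn-1-yl)silane, via lithium acetylide 20 (not isolated)
Conditions: n-BuLi (2.1 equiv), THF, −78 to 0 °C; then TMSCl, −78 °C to rt
Reagents that add atoms: chlorotrimethylsilane, C[Si](C)(C)Cl
Why: The second stage of the Corey–Fuchs sequence (Li/Br exchange, Fritsch–Buttenberg–Wiechell rearrangement, deprotonation) gives the acetylide, which is silylated in the same flask so that the alkyne is blocked during the later hydroboration and coupling.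

Step 14
Reactants: 13 (2S)-2-(3-iodobut-3-en-1-yl)-6-methoxy-5-(methoxymethoxy)-2-methyl-2H-chromene; 21 (R)-trimethyl(3-methylhex-5-en-1-yn-1-yl)silane
Product: 24 (2S)-6-methoxy-5-(methoxymethoxy)-2-methyl-2-[(7R)-7-methyl-3-methylidenenon-8-yn-1-yl]-2H-chromene, via alkylborane 22 (not isolated), via silyl enyne 23 (not isolated)
Conditions: 21, 9-BBN (1.1 equiv), THF, 0 °C to rt; then 13, Pd(dppf)Cl2·CH2Cl2 (5 mol %), AsPh3, Cs2CO3, DMF–H2O, rt; then MeOH, rt
Reagents that add atoms: none
Why: Chemoselective 9-BBN hydroboration of the terminal alkene (the silyl-capped alkyne is inert) and room-temperature B-alkyl Suzuki–Miyaura coupling with the alkenyl iodide build the 1,1-disubstituted alkene, fast transmetalation should outrun 5-exo Heck insertion into the hindered C3=C4 bond, and carbonate/MeOH then removes the C-silyl group; no stereocentre is affected.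

Step 15
Reactants: 24 (2S)-6-methoxy-5-(methoxymethoxy)-2-methyl-2-[(7R)-7-methyl-3-methylidenenon-8-yn-1-yl]-2H-chromene
Product: 27 (2S)-2-{2-[(1R,3R)-1,3-dimethyl-2-methylidenecyclohexyl]ethyl}-6-methoxy-5-(methoxymethoxy)-2-methyl-2H-chromene, via alkenylpalladium 25 (not isolated), via neopentylpalladium 26 (not isolated)
Conditions: Pd2(dba)3·CHCl3 (5 mol %), P(o-Tol)3 (20 mol %), AcOH (2 equiv), Et3SiH (5 equiv), toluene, rt to 40 °C
Reagents that add atoms: none
Why: Pd(0) and AcOH give H–Pd–OAc, which adds across the terminal alkyne with Pd at the internal carbon (25); syn-carbopalladation of the 1,1-disubstituted alkene forms C1′–C2′ and leaves the neopentyl-type σ-alkylpalladium 26, which has no β-hydrogen and is reduced by Et3SiH (Pd–OAc/Si–H exchange, C–H reductive elimination) to the C1′ methyl group. The closest known reaction type is the palladium-hydride-initiated reductive cyclisation of 1,6- and 1,7-enynes, the hydride-terminated relative of enyne cycloisomerisation and of the reductive Heck reaction. Only the cyclohexane is closed, in the 6-exo-trig mode with respect to the alkene. C1′ is controlled by C3′: the four-centre insertion requires the alkene CH2 (the future methyl) to stand roughly perpendicular to the alkenyl plane, that is pseudo-axial in a chair, so the chair with the C3′ methyl and the long C1′ chain both pseudo-equatorial is preferred, whereas attack on the other alkene face would force the C3′ methyl into a 1,3-diaxial contact with CH2–Pd, and this should give the (1′R,3′R) isomer in which C3′–CH3 and the chain are cis. C3′ and C2 are spectators and are not epimerisable under these conditions. The step needs hydropalladation of the alkyne in preference to the two alkenes, secured by the stronger binding of the unhindered terminal alkyne, and hydride capture of 26 before it inserts into the new methylidene (3-exo) or into C3=C4 (6-exo), secured by the excess of silane and by the quaternary carbons that shield both alkenes.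

Step 16
Reactants: 27 (2S)-2-{2-[(1R,3R)-1,3-dimethyl-2-methylidenecyclohexyl]ethyl}-6-methoxy-5-(methoxymethoxy)-2-methyl-2H-chromene
Product: 28 (2S)-2-{2-[(1R,3R)-1,3-dimethyl-2-methylidenecyclohexyl]ethyl}-6-methoxy-2-methyl-2H-chromen-5-ol
Conditions: ZnBr2 (1 equiv), n-PrSH (2 equiv), CH2Cl2, 0 °C, minutes; dim light
Reagents that add atoms: none
Why: Lewis acid/thiol cleavage of the phenolic MOM acetal (ZnBr2 activates, the thiol traps the oxocarbenium ion) is fast at 0 °C and needs no Brønsted acid, which should spare the exocyclic methylene and the ionisable C2–O bond.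

Step 17
Reactants: 28 (2S)-2-{2-[(1R,3R)-1,3-dimethyl-2-methylidenecyclohexyl]ethyl}-6-methoxy-2-methyl-2H-chromen-5-ol
Product: 29 metachromin E
Conditions: Fremy's salt (2.5 equiv), KH2PO4 buffer, acetone–H2O, rt, dim light
Reagents that add atoms: potassium nitrosodisulfonate (Fremy's salt), [O]N(S(=O)(=O)[O-])S(=O)(=O)[O-].[K+].[K+]
Why: Teuber oxidation: the phenoxyl radical made by the first equivalent of nitrosodisulfonate couples with the second at the free para position C8 (both ortho positions are substituted), loss of imidodisulfonate gives the 5,8-quinone, and the isolated and chromene alkenes are inert to this radical.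

Compound list
1 | 5-bromo-2-methoxyphenol | COc1ccc(Br)cc1O | starting material
2 | 4-bromo-1-methoxy-2-(methoxymethoxy)benzene | COCOc1cc(Br)ccc1OC | intermediate
3 | [6-bromo-3-methoxy-2-(methoxymethoxy)phenyl]lithium | [Li]c1c(Br)ccc(OC)c1OCOC | intermediate
4 | 1-bromo-2-iodo-4-methoxy-3-(methoxymethoxy)benzene | COCOc1c(I)c(Br)ccc1OC | intermediate
5 | (S)-(+)-linalool | C=C[C@@](C)(O)CCC=C(C)C | starting material
6 | (3R)-1-(9-borabicyclo[3.3.1]nonan-9-yl)-3,7-dimethyloct-6-en-3-ol (same spatial arrangement as 5) | CC(C)=CCC[C@@](O)(C)CCB1C2CCCC1CCC2 | intermediate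
7 | (3S)-1-[6-bromo-3-methoxy-2-(methoxymethoxy)phenyl]-3,7-dimethyloct-6-en-3-ol | CC(C)=CCC[C@@](O)(C)CCc1c(Br)ccc(OC)c1OCOC | intermediate
8 | (2S)-6-methoxy-5-(methoxymethoxy)-2-methyl-2-(4-methylpent-3-en-1-yl)chromane | CC(C)=CCC[C@@]1(C)CCc2c(O1)ccc(OC)c2OCOC | intermediate
9 | 3-[(2R)-6-methoxy-5-(methoxymethoxy)-2-methylchroman-2-yl]propanal | O=CCC[C@@]1(C)CCc2c(O1)ccc(OC)c2OCOC | intermediate
10 | (2S)-2-(but-3-yn-1-yl)-6-methoxy-5-(methoxymethoxy)-2-methylchromane | C#CCC[C@@]1(C)CCc2c(O1)ccc(OC)c2OCOC | intermediate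
11 | (2S)-2-(but-3-yn-1-yl)-6-methoxy-5-(methoxymethoxy)-2-methyl-2H-chromene | C#CCC[C@@]1(C)C=Cc2c(O1)ccc(OC)c2OCOC | intermediate
12 | diisobutyl{4-[(2S)-6-methoxy-5-(methoxymethoxy)-2-methyl-2H-chromen-2-yl]but-1-en-2-yl}alane | C=C([Al](CC(C)C)CC(C)C)CC[C@@]1(C)C=Cc2c(O1)ccc(OC)c2OCOC | intermediate
13 | (2S)-2-(3-iodobut-3-en-1-yl)-6-methoxy-5-(methoxymethoxy)-2-methyl-2H-chromene | C=C(I)CC[C@@]1(C)C=Cc2c(O1)ccc(OC)c2OCOC | intermediate
14 | (S)-4-benzyl-3-propionyloxazolidin-2-one | CCC(=O)N1[C@@H](Cc2ccccc2)COC1=O | starting material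
15 | sodium (Z)-enolate of 14 | C/C=C(\[O-])N1[C@@H](Cc2ccccc2)COC1=O.[Na+] | intermediate
16 | (S)-4-benzyl-3-[(R)-2-methylpent-4-enoyl]oxazolidin-2-one | C=CC[C@@H](C)C(=O)N1[C@@H](Cc2ccccc2)COC1=O | intermediate
17 | (R)-2-methylpent-4-en-1-ol | C=CC[C@@H](C)CO | intermediate
18 | (R)-2-methylpent-4-enal | C=CC[C@@H](C)C=O | intermediate
19 | (R)-1,1-dibromo-3-methylhexa-1,5-diene | C=CC[C@@H](C)C=C(Br)Br | intermediate
20 | lithium (R)-3-methylhex-5-en-1-yn-1-ide | [Li]C#C[C@H](C)CC=C | intermediate
21 | (R)-trimethyl(3-methylhex-5-en-1-yn-1-yl)silane | C[Si](C)(C)C#C[C@H](C)CC=C | intermediate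
22 | [(R)-6-(9-borabicyclo[3.3.1]nonan-9-yl)-3-methylhex-1-yn-1-yl]trimethylsilane | C[Si](C)(C)C#C[C@H](C)CCCB1C2CCCC1CCC2 | intermediate
23 | (2S)-6-methoxy-5-(methoxymethoxy)-2-methyl-2-[(7R)-7-methyl-3-methylidene-9-(trimethylsilyl)non-8-yn-1-yl]-2H-chromene | C[Si](C)(C)C#C[C@H](C)CCCC(=C)CC[C@@]1(C)C=Cc2c(O1)ccc(OC)c2OCOC | intermediate
24 | (2S)-6-methoxy-5-(methoxymethoxy)-2-methyl-2-[(7R)-7-methyl-3-methylidenenon-8-yn-1-yl]-2H-chromene | C#C[C@H](C)CCCC(=C)CC[C@@]1(C)C=Cc2c(O1)ccc(OC)c2OCOC | intermediate
25 | alkenylpalladium(II) acetate from hydropalladation of 24 (Pd on the future C2′; phosphine ligands omitted) | C=C([Pd]OC(C)=O)[C@H](C)CCCC(=C)CC[C@@]1(C)C=Cc2c(O1)ccc(OC)c2OCOC | intermediate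
26 | neopentyl-type alkylpalladium(II) acetate after ring closure (Pd on the future C1′ methyl; phosphine ligands omitted) | C=C1[C@H](C)CCC[C@]1(C[Pd]OC(C)=O)CC[C@@]1(C)C=Cc2c(O1)ccc(OC)c2OCOC | intermediate
27 | (2S)-2-{2-[(1R,3R)-1,3-dimethyl-2-methylidenecyclohexyl]ethyl}-6-methoxy-5-(methoxymethoxy)-2-methyl-2H-chromene | C=C1[C@H](C)CCC[C@]1(C)CC[C@@]1(C)C=Cc2c(O1)ccc(OC)c2OCOC | intermediate
28 | (2S)-2-{2-[(1R,3R)-1,3-dimethyl-2-methylidenecyclohexyl]ethyl}-6-methoxy-2-methyl-2H-chromen-5-ol | C=C1[C@H](C)CCC[C@]1(C)CC[C@@]1(C)C=Cc2c(O1)ccc(OC)c2O | intermediate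
29 | metachromin E, (2S)-2-{2-[(1R,3R)-1,3-dimethyl-2-methylidenecyclohexyl]ethyl}-6-methoxy-2-methyl-2H-chromene-5,8-dione | C=C1[C@H](C)CCC[C@]1(C)CC[C@@]1(C)C=CC2=C(O1)C(=O)C=C(OC)C2=O | target

Total step count: 17
Longest linear sequence: 12 steps (1 to 29 through steps 1–8 and 14–17)

Steps most likely to fail

**1. Step 15 (key step).**
- What may go wrong: hydride capture of the alkenylpalladium before the slow 6-exo closure onto a 1,1-disubstituted alkene; insufficient facial selectivity in the carbopalladation; or escape of the neopentylpalladium through 3-exo insertion and ring expansion.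
- Fallback: it sets out from 24 and comes back at 27. The alkyne of 24 is first converted by nickel-catalysed α-hydroalumination and iodinolysis (as in step 8) into the 2-iodo-1-alkene (2S)-2-[(7R)-8-iodo-7-methyl-3-methylidenenon-8-en-1-yl]-6-methoxy-5-(methoxymethoxy)-2-methyl-2H-chromene F1.
- The ring is then closed by a reductive Heck cyclisation (Pd(OAc)2, phosphine, HCO2Na, n-Bu4NCl, DMF, 60 °C). The alkenylpalladium now arises by oxidative addition in the absence of any hydride on palladium, so it can only cyclise. Formate reduces the neopentylpalladium afterwards.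
- If substrate control of the alkene face is too weak, a chiral bisphosphine can be matched to the C3′ centre.

**2. Step 3.**
- What may go wrong: sluggish oxidative addition and transmetalation at the doubly ortho-substituted C–I bond, protodeboronation of the alkylborane, or a second coupling at C–Br.
- Fallback: it sets out from 4 and 5 and comes back at 7. A Heck reaction of 4 with the vinyl group of 5 (Pd(OAc)2, n-Bu4NCl, NaHCO3, DMF, 60 °C) is used. The tertiary carbinol carbon carries no hydrogen, so no ketone can form. This should give (1E,3S)-1-[6-bromo-3-methoxy-2-(methoxymethoxy)phenyl]-3,7-dimethylocta-1,6-dien-3-ol F2.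
- The disubstituted alkene of F2 is then reduced with diimide (2-nitrobenzenesulfonylhydrazide, Et3N, CH2Cl2, rt). This should proceed in preference to the trisubstituted alkene and without loss of the aryl bromide.

**3. Step 7.**
- What may go wrong: adduct formation or over-oxidation of the very electron-rich arene by DDQ, loss of the MOM group, or erosion of the C2 configuration by thermal electrocyclic opening of the chromene during prolonged heating.
- Fallback: it sets out from 10 and comes back at 11 through oxygenation, reduction and dehydration instead of direct dehydrogenation.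
- Benzylic oxidation with IBX (DMSO–fluorobenzene, 80 °C) should give (2S)-2-(but-3-yn-1-yl)-6-methoxy-5-(methoxymethoxy)-2-methylchroman-4-one F3.
- NaBH4 in MeOH at 0 °C then reduces it to (2S)-2-(but-3-yn-1-yl)-6-methoxy-5-(methoxymethoxy)-2-methylchroman-4-ol F4, obtained as C4 epimers.
- Catalytic PPTS in toluene at 60 °C dehydrates this doubly oxygen-activated benzylic alcohol to 11.

Further compounds
F1 | step 15 | (2S)-2-[(7R)-8-iodo-7-methyl-3-methylidenenon-8-en-1-yl]-6-methoxy-5-(methoxymethoxy)-2-methyl-2H-chromene | C=C(I)[C@H](C)CCCC(=C)CC[C@@]1(C)C=Cc2c(O1)ccc(OC)c2OCOC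
F2 | step 3 | (1E,3S)-1-[6-bromo-3-methoxy-2-(methoxymethoxy)phenyl]-3,7-dimethylocta-1,6-dien-3-ol | CC(C)=CCC[C@@](O)(C)/C=C/c1c(Br)ccc(OC)c1OCOC
F3 | step 7 | (2S)-2-(but-3-yn-1-yl)-6-methoxy-5-(methoxymethoxy)-2-methylchroman-4-one | C#CCC[C@@]1(C)CC(=O)c2c(O1)ccc(OC)c2OCOC
F4 | step 7 | (2S)-2-(but-3-yn-1-yl)-6-methoxy-5-(methoxymethoxy)-2-methylchroman-4-ol (C4 epimers) | C#CCC[C@@]1(C)CC(O)c2c(O1)ccc(OC)c2OCOC
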